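**Plan**

- Numbering (core as a 2-benzofuranone): C1 lactone C=O, O2, C3 (OCH2), C3a (quaternary, carries the side chain), C4 ketone, C5=C6, C7 (CH2), C7a (C–OH).
- Retrosynthesis: the enone is traced back to a β-amino silyl enol ether (N on C6, O–Si on C4). Then C6–C7 and C3a–C7a are cut together as one [4+2] retron. Then come the C3–O2 ester, the C6–N bond, the C4–C5 alkynyl bond and the pyranone (lactonisation, alkyne coupling, acetoacetate alkylation).
- Enabling feature: the lactone bridge C3–O2–C1 spans the fusion bond C3a–C7a and ties a diene terminus (C3a) to a dienophile carbon (C7a). The 4-oxo-5-ene is a latent 1-amino-3-siloxy diene C3a=C4–C5=C6 and the 7a-OH beside C1=O is a latent pyruvate enol C7=C7a. The oxygens on C4 and C7a sit 1,3 across C3a, so one R2Si can bridge them into a nine-membered ring.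
- Forward order: 2-pyranone ring (steps 1–4); side-chain elaboration to an acyclic vinylogous-amide pyruvate ester (steps 5–10); temporary nine-membered silylene ring, then cyclohexene and γ-lactone together by transannular Diels–Alder reaction (step 11); silicon bridge and amine removed as the enone is unveiled (step 12).
- Stereochemistry: C3a and C7a are both set in step 11. The absolute sense comes from a (2R,5R)-2,5-diphenylpyrrolidine auxiliary on C6, lost in step 12. The trans ring fusion comes from the O–Si–O bridge (C7a oxygen endo) and the ring-locked enol ether geometry.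

Key step: step 11

Remark: the stereocentre α to the ketone (future C3a) is carried as a racemate or epimer mixture from step 5 to step 11, where it is planarised; the bromide and 3-ethynylfuran are taken as purchasable.

**Route**

Step 1
Reactants: 1 tert-butyl acetoacetate; 2 5-(2-bromoethyl)-2,2-dimethyl-1,3-dioxane
Product: 3 tert-butyl 2-acetyl-4-(2,2-dimethyl-1,3-dioxan-5-yl)butanoate (racemic)
Conditions: NaH, THF/DMF, 0 °C; then 2, NaI (cat.), 60 °C
Reagents that add atoms: none
Why: C-alkylation of the sodium enolate of a β-keto ester with a primary bromide (acetoacetic ester alkylation, iodide catalysis) should attach the arm that carries the masked 1,3-diol; the new α-centre is racemic and becomes sp2 in step 2.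

Step 2
Reactants: 3 tert-butyl 2-acetyl-4-(2,2-dimethyl-1,3-dioxan-5-yl)butanoate
Product: 4 tert-butyl (2Z)-2-[2-(2,2-dimethyl-1,3-dioxan-5-yl)ethyl]-3-[(trifluoromethanesulfonyl)oxy]but-2-enoate
Conditions: NaH, Et2O, 0 °C; Tf2O, −78 → 0 °C
Reagents that add atoms: trifluoromethanesulfonic anhydride, O=S(=O)(OS(=O)(=O)C(F)(F)F)C(F)(F)F
Why: O-triflation of the chelated sodium enolate in a weakly coordinating medium (enol triflate formation) is expected to place the triflate cis to the ester, the geometry that the lactonisation of step 4 needs.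

Step 3
Reactants: 4 the Z enol triflate; 5 3-ethynylfuran
Product: 6 tert-butyl (2Z)-2-[2-(2,2-dimethyl-1,3-dioxan-5-yl)ethyl]-5-(furan-3-yl)-3-methylpent-2-en-4-ynoate
Conditions: PdCl2(PPh3)2 (3 mol %), CuI (5 mol %), Et3N, THF, 23 °C
Reagents that add atoms: none
Why: Sonogashira coupling of an enol triflate with a terminal alkyne proceeds with retention of alkene geometry and so should put the furyl alkyne cis to the ester.

Step 4
Reactants: 6 the Z enynoate
Product: 8 6-(furan-3-yl)-3-[4-hydroxy-3-(hydroxymethyl)butyl]-4-methyl-2H-pyran-2-one, via pyranone acetonide 7 (not isolated)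
Conditions: Ph3PAuCl (5 mol %), AgSbF6 (5 mol %), CH2Cl2, 23 °C; concentrate; AcOH/THF/H2O (3:1:1), 40 °C
Reagents that add atoms: none
Why: π-acid activation of the alkyne should trigger 6-endo-dig attack of the ester carbonyl oxygen at the furyl-bearing alkyne carbon with loss of isobutene (gold-catalysed lactonisation of a tert-butyl enynoate to a 2-pyranone), and mild aqueous acid then hydrolyses the acetonide.

Step 5
Reactants: 8 the pyranone diol
Product: 9 3-[3-({[tert-butyl(dimethyl)silyl]oxy}methyl)-4-hydroxybutyl]-6-(furan-3-yl)-4-methyl-2H-pyran-2-one (racemic)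
Conditions: TBSCl (1.0 equiv), imidazole, DMF, 0 °C (diol and bis-silyl ether recycled)
Reagents that add atoms: tert-butyldimethylsilyl chloride, CC(C)(C)[Si](C)(C)Cl
Why: statistical monosilylation of the symmetrical 1,3-diol (silyl ether formation) differentiates the two arms; the new centre is racemic, which is harmless because it is planarised in step 11.

Step 6
Reactants: 9 the monosilyl ether
Product: 10 2-({[tert-butyl(dimethyl)silyl]oxy}methyl)-4-[6-(furan-3-yl)-4-methyl-2-oxo-2H-pyran-3-yl]butanal (racemic)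
Conditions: Dess–Martin periodinane, CH2Cl2, 0 → 23 °C
Reagents that add atoms: none
Why: Dess–Martin oxidation of a primary alcohol to the aldehyde is mild enough for the β-silyloxy aldehyde, the furan and the pyranone.

Step 7
Reactants: 10 the aldehyde
Product: 11 3-[3-({[tert-butyl(dimethyl)silyl]oxy}methyl)-4-hydroxyhex-5-yn-1-yl]-6-(furan-3-yl)-4-methyl-2H-pyran-2-one (diastereomer mixture)
Conditions: HC≡CMgBr, THF, −78 → −20 °C; aq. NH4Cl
Reagents that add atoms: ethynylmagnesium bromide, C#C[Mg]Br
Why: Grignard addition of the alkynyl reagent to the aldehyde at low temperature should outrun attack on the pyranone; the carbinol diastereomers converge on oxidation in step 8.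

Step 8
Reactants: 11 the propargylic alcohol; 12 (2R,5R)-2,5-diphenylpyrrolidine
Product: 14 3-[(5E)-3-({[tert-butyl(dimethyl)silyl]oxy}methyl)-6-[(2R,5R)-2,5-diphenylpyrrolidin-1-yl]-4-oxohex-5-en-1-yl]-6-(furan-3-yl)-4-methyl-2H-pyran-2-one, via ynone 13 (not isolated)
Conditions: MnO2, CH2Cl2, 23 °C; filter; 12, CH2Cl2, 23 → 40 °C
Reagents that add atoms: none
Why: MnO2 oxidises the propargylic alcohol to the terminal ynone, and conjugate (aza-Michael) addition of the secondary amine should give the E vinylogous amide, which places the auxiliary on the future C6.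

Step 9
Reactants: 14 the silyl-protected vinylogous amide
Product: 15 3-[(5E)-6-[(2R,5R)-2,5-diphenylpyrrolidin-1-yl]-3-(hydroxymethyl)-4-oxohex-5-en-1-yl]-6-(furan-3-yl)-4-methyl-2H-pyran-2-one
Conditions: HF·pyridine, pyridine, THF, 0 → 23 °C
Reagents that add atoms: none
Why: buffered fluoride cleavage of the primary silyl ether (desilylation) should leave the vinylogous amide, the pyranone and the furan untouched.

Step 10
Reactants: 15 the primary alcohol; 16 pyruvic acid
Product: 17 (4E)-5-[(2R,5R)-2,5-diphenylpyrrolidin-1-yl]-2-{2-[6-(furan-3-yl)-4-methyl-2-oxo-2H-pyran-3-yl]ethyl}-3-oxopent-4-en-1-yl 2-oxopropanoate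
Conditions: DIC, DMAP (cat.), CH2Cl2, −20 → 0 °C
Reagents that add atoms: none
Why: Steglich esterification of the primary alcohol delivers the future lactone bridge together with C1, C7a and C7 at the ketone oxidation level.

Step 11
Reactants: 17 the vinylogous-amide pyruvate ester
Product: 21 silylene-bridged cycloadduct (3aS,6S,7aR; O–Si(iPr)2–O bridge from the C4 enol oxygen to the C7a oxygen; trans-fused lactone; auxiliary on C6), via chlorosilyl enol ether 18 (not isolated), via cyclic silyloxy iminium triflate 19 (not isolated), via macrocyclic silylene bis-enol ether 20 (not isolated)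
Conditions: iPr2SiCl2 (1.05 equiv), Et3N (4 equiv), CH2Cl2, 0 → 23 °C; dilute to 2 mM; AgOTf (AgOSO2CF3, 1.1 equiv), −40 → 23 °C; then 40 °C
Reagents that add atoms: dichlorodi(propan-2-yl)silane, CC(C)[Si](Cl)(Cl)C(C)C
Why: Proposed new method: soft enolisation first converts the pyruvate ketone into chlorosilyl enol ether 18, AgOSO2CF3 then ionises Si–Cl so that the vinylogous amide oxygen is silylated intramolecularly (nine-membered ring closed by reversible O–Si bond formation, 19) and Et3N removes C3a–H inside that ring, which gives the 1-amino-3-siloxy diene C3a=C4–C5=C6 of 20 only with C3 and the C4 oxygen cis and only after the electrophilic ketone has gone (no Mukaiyama-type aldol escape). Diene and enol ether C7=C7a then react across the ring in a concerted suprafacial transannular [4+2] cycloaddition: bonds C6–C7 and C3a–C7a close the cyclohexene, and the C3a–C7a bond at the same time divides the nine-membered ring into the five-membered lactone and a six-membered 1,3-dioxa-2-silinane. The closest known reaction types are Diels–Alder reactions of chiral 1-amino-3-siloxy dienes, ester-tethered intramolecular and transannular Diels–Alder reactions and silicon-tethered cycloadditions; their union in one doubly bridged nine-membered silyl bis-enol ether with a fully substituted diene terminus is without direct precedent. Regiochemistry is enforced by the ester bridge (C3a must meet C7a, against the polarisation of the diene), and the O–Si–O bridge can span the C4 and C7a oxygens only if the C7a oxygen is endo, so the lactone carbonyl is exo and the ring fusion trans (side chain and C7a oxygen anti). The absolute configuration of C3a, and through the bridges of C7a, is set by the diene face attacked: the (2R,5R)-pyrrolidine lies in the diene plane and its phenyl group on the open side of C6 should screen one face, so that C7 adds to the other, while the amino group, kept outside by the E enamine, fixes the temporary centre C6. The step therefore needs π-facial selectivity (auxiliary), endo/exo and enol-geometry control (temporary ring) and ring closure instead of oligomerisation (high dilution, reversible Si–O bond formation to the iminium).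

Step 12
Reactants: 21 the silylene-bridged cycloadduct
Product: 22 (3aR,7aR)-3a-{2-[6-(furan-3-yl)-4-methyl-2-oxo-2H-pyran-3-yl]ethyl}-7a-hydroxy-3,3a,7,7a-tetrahydro-2-benzofuran-1,4-dione (target)
Conditions: aq. HF (48%), MeCN, 0 → 23 °C
Reagents that add atoms: none
Why: fluoride should cleave both Si–O bonds, the freed C4 ketone is protonated at C5 and the resulting β-amino ketone expels the pyrrolidine (desilylation followed by retro-aza-Michael elimination) to unveil the enone and the tertiary alcohol; C3a and C7a are quaternary and cannot epimerise, and the acidic medium avoids retro-aldol cleavage.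

**Compound list**

1 | tert-butyl 3-oxobutanoate (tert-butyl acetoacetate) | CC(=O)CC(=O)OC(C)(C)C | starting material
2 | 5-(2-bromoethyl)-2,2-dimethyl-1,3-dioxane | BrCCC1COC(C)(C)OC1 | starting material
3 | tert-butyl 2-acetyl-4-(2,2-dimethyl-1,3-dioxan-5-yl)butanoate (racemic) | CC(=O)C(CCC1COC(C)(C)OC1)C(=O)OC(C)(C)C | intermediate
4 | tert-butyl (2Z)-2-[2-(2,2-dimethyl-1,3-dioxan-5-yl)ethyl]-3-[(trifluoromethanesulfonyl)oxy]but-2-enoate | CC(C)(C)OC(=O)/C(CCC1COC(C)(C)OC1)=C(/C)OS(=O)(=O)C(F)(F)F | intermediate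
5 | 3-ethynylfuran | C#Cc1ccoc1 | starting material
6 | tert-butyl (2Z)-2-[2-(2,2-dimethyl-1,3-dioxan-5-yl)ethyl]-5-(furan-3-yl)-3-methylpent-2-en-4-ynoate | CC(C)(C)OC(=O)/C(CCC1COC(C)(C)OC1)=C(/C)C#Cc1ccoc1 | intermediate
7 | 3-[2-(2,2-dimethyl-1,3-dioxan-5-yl)ethyl]-6-(furan-3-yl)-4-methyl-2H-pyran-2-one | Cc1cc(-c2ccoc2)oc(=O)c1CCC1COC(C)(C)OC1 | intermediate
8 | 6-(furan-3-yl)-3-[4-hydroxy-3-(hydroxymethyl)butyl]-4-methyl-2H-pyran-2-one | Cc1cc(-c2ccoc2)oc(=O)c1CCC(CO)CO | intermediate
9 | 3-[3-({[tert-butyl(dimethyl)silyl]oxy}methyl)-4-hydroxybutyl]-6-(furan-3-yl)-4-methyl-2H-pyran-2-one (racemic) | Cc1cc(-c2ccoc2)oc(=O)c1CCC(CO)CO[Si](C)(C)C(C)(C)C | intermediate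
10 | 2-({[tert-butyl(dimethyl)silyl]oxy}methyl)-4-[6-(furan-3-yl)-4-methyl-2-oxo-2H-pyran-3-yl]butanal (racemic) | Cc1cc(-c2ccoc2)oc(=O)c1CCC(C=O)CO[Si](C)(C)C(C)(C)C | intermediate
11 | 3-[3-({[tert-butyl(dimethyl)silyl]oxy}methyl)-4-hydroxyhex-5-yn-1-yl]-6-(furan-3-yl)-4-methyl-2H-pyran-2-one (diastereomer mixture) | Cc1cc(-c2ccoc2)oc(=O)c1CCC(CO[Si](C)(C)C(C)(C)C)C(O)C#C | intermediate
12 | (2R,5R)-2,5-diphenylpyrrolidine | N1[C@@H](c2ccccc2)CC[C@@H]1c1ccccc1 | starting material
13 | 3-[3-({[tert-butyl(dimethyl)silyl]oxy}methyl)-4-oxohex-5-yn-1-yl]-6-(furan-3-yl)-4-methyl-2H-pyran-2-one (racemic) | Cc1cc(-c2ccoc2)oc(=O)c1CCC(CO[Si](C)(C)C(C)(C)C)C(=O)C#C | intermediate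
14 | 3-[(5E)-3-({[tert-butyl(dimethyl)silyl]oxy}methyl)-6-[(2R,5R)-2,5-diphenylpyrrolidin-1-yl]-4-oxohex-5-en-1-yl]-6-(furan-3-yl)-4-methyl-2H-pyran-2-one (epimers at chain C3) | Cc1cc(-c2ccoc2)oc(=O)c1CCC(CO[Si](C)(C)C(C)(C)C)C(=O)/C=C/N1[C@@H](c2ccccc2)CC[C@@H]1c1ccccc1 | intermediate
15 | 3-[(5E)-6-[(2R,5R)-2,5-diphenylpyrrolidin-1-yl]-3-(hydroxymethyl)-4-oxohex-5-en-1-yl]-6-(furan-3-yl)-4-methyl-2H-pyran-2-one (epimers at chain C3) | Cc1cc(-c2ccoc2)oc(=O)c1CCC(CO)C(=O)/C=C/N1[C@@H](c2ccccc2)CC[C@@H]1c1ccccc1 | intermediate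
16 | pyruvic acid (2-oxopropanoic acid) | CC(=O)C(=O)O | starting material
17 | (4E)-5-[(2R,5R)-2,5-diphenylpyrrolidin-1-yl]-2-{2-[6-(furan-3-yl)-4-methyl-2-oxo-2H-pyran-3-yl]ethyl}-3-oxopent-4-en-1-yl 2-oxopropanoate (epimers at C2) | Cc1cc(-c2ccoc2)oc(=O)c1CCC(COC(=O)C(C)=O)C(=O)/C=C/N1[C@@H](c2ccccc2)CC[C@@H]1c1ccccc1 | intermediate
18 | (4E)-5-[(2R,5R)-2,5-diphenylpyrrolidin-1-yl]-2-{2-[6-(furan-3-yl)-4-methyl-2-oxo-2H-pyran-3-yl]ethyl}-3-oxopent-4-en-1-yl 2-{[chlorodi(propan-2-yl)silyl]oxy}prop-2-enoate (epimers at C2) | Cc1cc(-c2ccoc2)oc(=O)c1CCC(COC(=O)C(=C)O[Si](Cl)(C(C)C)C(C)C)C(=O)/C=C/N1[C@@H](c2ccccc2)CC[C@@H]1c1ccccc1 | intermediate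
19 | triflate salt of the ring-closed silyloxy iminium ion: nine-membered 1,3,7-trioxa-2-silacyclononan-8-one with 9-methylidene and 2,2-di(propan-2-yl) groups; C4 of that ring carries the exocyclic C=C–C=N(+) unit of the (2R,5R)-2,5-diphenylpyrrolidinium and C5 (sp3, epimers) carries the pyranonylethyl chain; cation delocalised with exocyclic C=C geometry undefined | C=C1O[Si](C(C)C)(C(C)C)OC(=CC=[N+]2[C@@H](c3ccccc3)CC[C@@H]2c2ccccc2)C(CCc2c(C)cc(-c3ccoc3)oc2=O)COC1=O.[O-]S(=O)(=O)C(F)(F)F | intermediate
20 | (4Z)-4-{(E)-2-[(2R,5R)-2,5-diphenylpyrrolidin-1-yl]ethenyl}-5-{2-[6-(furan-3-yl)-4-methyl-2-oxo-2H-pyran-3-yl]ethyl}-9-methylidene-2,2-di(propan-2-yl)-1,3,7-trioxa-2-silacyclonon-4-en-8-one | C=C1O[Si](C(C)C)(C(C)C)O/C(/C=C/N2[C@@H](c3ccccc3)CC[C@@H]2c2ccccc2)=C(CCc2c(C)cc(-c3ccoc3)oc2=O)\COC1=O | intermediate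
21 | (3aS,6S,7aR)-6-[(2R,5R)-2,5-diphenylpyrrolidin-1-yl]-3a-{2-[6-(furan-3-yl)-4-methyl-2-oxo-2H-pyran-3-yl]ethyl}-3,3a,6,7-tetrahydro-2-benzofuran-1-one whose C4 enol oxygen and C7a oxygen are joined by a di(propan-2-yl)silanediyl bridge (same spatial arrangement at C3a and C7a as in 22; the 3a descriptor differs only through the priority change) | Cc1cc(-c2ccoc2)oc(=O)c1CC[C@@]12COC(=O)[C@@]1(O[Si](C(C)C)(C(C)C)O3)C[C@H](N4[C@@H](c5ccccc5)CC[C@@H]4c4ccccc4)C=C23 | intermediate
22 | (3aR,7aR)-3a-{2-[6-(furan-3-yl)-4-methyl-2-oxo-2H-pyran-3-yl]ethyl}-7a-hydroxy-3,3a,7,7a-tetrahydro-2-benzofuran-1,4-dione (trans-fused; OH and side chain anti) | Cc1cc(-c2ccoc2)oc(=O)c1CC[C@@]12COC(=O)[C@@]1(O)CC=CC2=O | target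

**Count**

Total steps: 12. Longest linear sequence: 12 steps (from 1 and 2 to 22).

**Steps most likely to fail**

1. Step 11. The risks are these:
   - intermolecular silylation (oligomerisation) instead of nine-membered ring closure;
   - ionisation of the allylic ester once the very electron-rich diene has formed;
   - a slow cycloaddition, because the diene terminus C3a is fully substituted and the bond pairing is forced against the polarisation of the diene;
   - weak π-facial discrimination, because the dienophile carbon that meets the auxiliary-bearing terminus is an unsubstituted CH2; the predicted sense rests on a steric model only.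

   The fallback uses known chemistry and sets out from 17. Double soft enolisation with TBSOTf and Et3N (CH2Cl2, −78 °C) gives the open-chain bis(silyl enol ether) triene F1, in which the pyruvate is a 2-silyloxyacrylate and the vinylogous amide a 1-amino-3-siloxy diene of mixed enol ether geometry. Heating in toluene (80–110 °C) brings about an ordinary ester-tethered intramolecular Diels–Alder reaction to the bis-silyl cycloadduct F2. The trans-fused isomer has to be separated from cis-fused and facial isomers, since only the auxiliary and the inherent exo preference act here. Aqueous HF in MeCN then removes both silyl groups and the amine, and the sequence comes back to the route at 22.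

2. Step 10. Carbodiimide-activated pyruvic acid may condense with itself, and acylation at the nucleophilic enaminone carbon may compete with O-acylation. The fallback sets out from 15 and changes the oxidation level of the acyl donor. Esterification with 2-[(tert-butyldimethylsilyl)oxy]propanoic acid (DIC, DMAP) gives the silyl lactate ester F3. HF·pyridine frees the lactate ester F4. Dess–Martin oxidation of its secondary alcohol gives the α-keto ester and returns to the route at 17.

3. Step 4. Closure may take the 5-exo-dig course to the ylidene butenolide instead of the 6-endo course, and adventitious acid from the cationic gold catalyst may degrade the furan. The fallback sets out from 6 and abandons π-acid activation of the ester. The tert-butyl ester is cleaved first (TMSOTf, 2,6-lutidine, CH2Cl2; aqueous work-up) to the (Z)-enynoic acid F5. The free acid is then lactonised with catalytic ZnBr2 in THF, a Lewis-acid lactonisation of (Z)-2-en-4-ynoic acids that favours the six-membered ring. This returns to the route at 7, which is hydrolysed to 8 as in step 4.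

Further compounds
F1 | step 11 | (4E)-3-{[tert-butyl(dimethyl)silyl]oxy}-5-[(2R,5R)-2,5-diphenylpyrrolidin-1-yl]-2-{2-[6-(furan-3-yl)-4-methyl-2-oxo-2H-pyran-3-yl]ethyl}penta-2,4-dien-1-yl 2-{[tert-butyl(dimethyl)silyl]oxy}prop-2-enoate (C2=C3 geometry mixed) | C=C(O[Si](C)(C)C(C)(C)C)C(=O)OCC(CCc1c(C)cc(-c2ccoc2)oc1=O)=C(O[Si](C)(C)C(C)(C)C)/C=C/N1[C@@H](c2ccccc2)CC[C@@H]1c1ccccc1
F2 | step 11 | (3aS,6S,7aR)-4,7a-bis{[tert-butyl(dimethyl)silyl]oxy}-6-[(2R,5R)-2,5-diphenylpyrrolidin-1-yl]-3a-{2-[6-(furan-3-yl)-4-methyl-2-oxo-2H-pyran-3-yl]ethyl}-3,3a,6,7-tetrahydro-2-benzofuran-1-one | Cc1cc(-c2ccoc2)oc(=O)c1CC[C@@]12COC(=O)[C@@]1(O[Si](C)(C)C(C)(C)C)C[C@H](N3[C@@H](c4ccccc4)CC[C@@H]3c3ccccc3)C=C2O[Si](C)(C)C(C)(C)C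
F3 | step 10 | (4E)-5-[(2R,5R)-2,5-diphenylpyrrolidin-1-yl]-2-{2-[6-(furan-3-yl)-4-methyl-2-oxo-2H-pyran-3-yl]ethyl}-3-oxopent-4-en-1-yl 2-{[tert-butyl(dimethyl)silyl]oxy}propanoate (lactate centre of either configuration) | Cc1cc(-c2ccoc2)oc(=O)c1CCC(COC(=O)C(C)O[Si](C)(C)C(C)(C)C)C(=O)/C=C/N1[C@@H](c2ccccc2)CC[C@@H]1c1ccccc1
F4 | step 10 | (4E)-5-[(2R,5R)-2,5-diphenylpyrrolidin-1-yl]-2-{2-[6-(furan-3-yl)-4-methyl-2-oxo-2H-pyran-3-yl]ethyl}-3-oxopent-4-en-1-yl 2-hydroxypropanoate | Cc1cc(-c2ccoc2)oc(=O)c1CCC(COC(=O)C(C)O)C(=O)/C=C/N1[C@@H](c2ccccc2)CC[C@@H]1c1ccccc1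
F5 | step 4 | (2Z)-2-[2-(2,2-dimethyl-1,3-dioxan-5-yl)ethyl]-5-(furan-3-yl)-3-methylpent-2-en-4-ynoic acid | OC(=O)/C(CCC1COC(C)(C)OC1)=C(/C)C#Cc1ccoc1
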